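Amounts first: the flask holds 0.020 M of substrate and receives 1.05 equivalents of partner, yet each substrate carried on to bis adduct costs two partners. With neither free partner nor tris adduct in this flask, the balance puts the substrate left at the bis adduct less 5 percentage points, so what remains depends on how the partner divides.

- larch: substrate 0.020 M; partner 0.021 M (fed, over 3.0 min); the very flask that is asked about, followed so far
- flask: substrate 0.020 M; partner 0.0210 M (fed, over 3.0 min); time 30 min
larch run (percent of the substrate charged)

| time / min | single product / % | tris adduct / % |
|---|---|---|
| 0.667 | 9.5 | 0 |
| 1.33 | 19.3 | 0.5 |
| 3.00 | 24.8 | 5.7 |
| 6.00 | 22.1 | 0 |

(scatter of a reading: 1 percentage point)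
- the moment within 30 min at which there is most single product
- the amount of single product, in percent of the substrate charged, at that time

Both steps consume partner, so dividing one rate by the other cancels c(partner) and time. Each substrate consumed gives one single product, while s times c(single)/c(substrate) single product goes on to bis adduct. Here s is the selectivity factor, the second step's rate constant over the first's.

In the first instants that ratio is small. At 0.667 min the flask has received 23.3% of partner per substrate, more than the 9.5% of single product read, so the rest stands as free partner or bis adduct. By 3.00 min single product reads 24.8% and tris adduct 5.7%. At 6.00 min tris adduct reads 0% and single product 22.1%.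

We assume partner is used up at that last reading. The balance then gives substrate 36.4% and bis adduct 41.4%. Letting c(single)/c(substrate) climb in a straight line with substrate consumed, we read s = 2.15.

Single product peaks when s times c(single) equals c(substrate). By our reckoning that means 23.9% of single product with 51.4% of substrate left. Partner bound as single product and bis adduct at that point has been fed by 2.09 min, and free partner and tris adduct put the peak later than that.

The forecast gives 25% at 3.2 min, above our amount: "So the peak falls at or just after the end of dosing."

    substrate + partner → single product (k = 1.97 M⁻¹ s⁻¹)
    partner + single product → bis adduct (k = 3.95 M⁻¹ s⁻¹)
    partner + bis adduct ⇌ tris adduct (K = 120 M⁻¹, k = 8.50 M⁻¹ s⁻¹)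

The flask peaks at 2.65 min with 25.0%, earlier than the forecast's time. At that moment substrate stands at 50.0% and single product at 25.0%, so s times their ratio is 1.07, close to one, as the peak condition asks.

With 0.084 M of partner, 4.20 equiv, the reckoning contains no partner charge, so s again gives 23.9%. The computed peak in that flask is 25.0%.

All runs were generated by integration with constants of no real substance, and the scatter is random.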